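The pyranone C ring (O1, C2, C3, C4, C4a, C8a) is the only ring built. It is cut at C4a–C4, C4–C3 and O1–C2 into an A-ring iodide, carbon monoxide and a B-ring aryl alkyne, which one Pd-catalysed carbonylative annulation reassembles. The feature exploited is the local symmetry of the A ring about the C4a···C7 axis: O1 and the 5-OH oxygen are interchangeable neighbours of C4a, whereas O7 lies para to it. The precursor is therefore a mirror-symmetric 2-iodoresorcinol that already carries the sulfate, masked as a neutral neopentyl diester, para to iodine, so the sulfation site is settled before the heterocycle exists and no triphenol is ever sulfated.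

Key step: step 7

Remark: the target has no stereocentre and no configurable double bond, so there is no enantiomer to select; the hydrogen sulfate (acid) form as drawn is taken as the final product.

Step 1
Reactants: 1 neopentyl alcohol (2,2-dimethylpropan-1-ol); 2 sulfuryl chloride
Product: 3 neopentyl chlorosulfate
Conditions: pyridine (1.0 equiv), Et2O, −78 °C → rt
Reagents that add atoms: none
Why: Chlorosulfation of a primary alcohol, in which the alcohol displaces one S–Cl bond of sulfuryl chloride with pyridine as HCl scavenger and the neopentyl skeleton blocks the SN2 return of chloride that degrades less hindered alkyl chlorosulfates.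

Step 2
Reactants: 4 3,5-bis(benzyloxy)phenol; 3 neopentyl chlorosulfate
Product: 5 3,5-bis(benzyloxy)phenyl neopentyl sulfate
Conditions: NaH (1.1 equiv), THF, 0 °C; then 3 (1.2 equiv), 0 °C → rt
Reagents that add atoms: none
Why: O-Sulfonylation (sulfate diester formation) of the only free phenol, since the sodium phenoxide attacks sulfur of 3 and displaces chloride while the neopentyl carbon is sterically closed and the benzyl ethers are inert.

Step 3
Reactants: 5 3,5-bis(benzyloxy)phenyl neopentyl sulfate
Product: 6 3,5-dihydroxyphenyl neopentyl sulfate
Conditions: H2 (1 atm), 10% Pd/C, EtOAc–EtOH, rt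
Reagents that add atoms: none
Why: Catalytic hydrogenolysis of benzyl aryl ethers under neutral conditions, in which the neopentyl aryl sulfate offers no benzylic or otherwise reducible bond and is retained.

Step 4
Reactants: 6 3,5-dihydroxyphenyl neopentyl sulfate
Product: 7 3,5-dihydroxy-4-iodophenyl neopentyl sulfate
Conditions: I2 (1.0 equiv), NaHCO3 (1.1 equiv), THF–H2O, 0 °C; Na2S2O3 quench, no acid in the work-up
Reagents that add atoms: iodine, II
Why: Electrophilic aromatic iodination under the aqueous bicarbonate protocol that takes resorcinols kinetically at the carbon between the hydroxyls; that carbon is ortho to both donors and para to the sulfate oxygen, the two alternatives adjoin the bulky, inductively withdrawing diester, and the acid-free work-up avoids iodine migration.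

Step 5
Reactants: 8 4-hydroxybenzaldehyde
Product: 9 4-(methoxymethoxy)benzaldehyde
Conditions: MOMCl (1.2 equiv), iPr2NEt (1.5 equiv), CH2Cl2, 0 °C → rt
Reagents that add atoms: chloromethyl methyl ether, COCCl
Why: Williamson-type O-alkylation (MOM protection) of the acidic para-formyl phenol with a hindered amine base, which leaves the aldehyde untouched.

Step 6
Reactants: 9 4-(methoxymethoxy)benzaldehyde
Product: 10 1-ethynyl-4-(methoxymethoxy)benzene
Conditions: dimethyl (1-diazo-2-oxopropyl)phosphonate (1.2 equiv), K2CO3 (2 equiv), MeOH, rt
Reagents that add atoms: dimethyl (1-diazo-2-oxopropyl)phosphonate, COP(=O)(OC)C(=[N+]=[N-])C(C)=O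
Why: Ohira–Bestmann variant of the Seyferth–Gilbert homologation, in which methanolysis of the reagent frees the diazomethylphosphonate anion, which olefinates the non-enolisable aldehyde and gives the terminal alkyne after loss of N2 and a 1,2-hydrogen shift, under conditions harmless to the MOM ether.

Step 7
Reactants: 7 3,5-dihydroxy-4-iodophenyl neopentyl sulfate; 10 1-ethynyl-4-(methoxymethoxy)benzene; 11 carbon monoxide
Product: 14 5-hydroxy-4'-(methoxymethoxy)flavon-7-yl neopentyl sulfate, via aryl ynone 12 (not isolated), via diethylamino enone 13 (not isolated)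
Conditions: PdCl2(dppf) (5 mol %), CO (1 atm), Et2NH (5 equiv), 10 (1.3 equiv), degassed DMF, 50 °C, no copper
Reagents that add atoms: none
Why: Pd(0) inserts into the C–I bond of 7, CO migratory insertion gives the 2,6-dihydroxyaroyl–Pd(II) iodide, and the alkynyl group of amine-deprotonated 10 is transferred and reductively eliminated, which forges C4a–C4 and C4–C3 with 11 as the C4 carbonyl and delivers ynone 12. Diethylamine then adds to 12 in conjugate fashion to give the push–pull enone 13, and an ortho hydroxyl attacks its β-carbon and expels the amine, so that O1–C2 forms by addition–elimination, in net terms a 6-endo closure of the pyranone ring, the only ring made. The closest known reaction type is the Pd-catalysed carbonylative Sonogashira annulation of o-iodophenols with terminal alkynes and CO to flavones in secondary-amine media. No stereocentre arises. Two selectivities are needed: carbonylative over direct coupling, which is favoured by the copper-free catalyst, a CO-saturated solution and the quick migration of the electron-rich, doubly ortho-substituted aryl group onto CO, and 6-endo over 5-exo closure, which passage through 13 secures since its β-carbon is the only site open to oxygen. Which hydroxyl closes is immaterial, because the mirror plane through C–I and C–OSO3 of 7 makes them equivalent; the spectator becomes the chelated 5-OH, the diester para to iodine ends on O7, and the moderate temperature and limited amine charge spare the neopentyl sulfate.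

Step 8
Reactants: 14 5-hydroxy-4'-(methoxymethoxy)flavon-7-yl neopentyl sulfate
Product: 15 apigenin 7-(neopentyl sulfate)
Conditions: TFA–CH2Cl2 (1:2), H2O (5 equiv), 0 °C → rt
Reagents that add atoms: none
Why: Acid-catalysed acetal hydrolysis of the MOM aryl ether, carried out while the sulfate is still a neutral neopentyl diester, a class that withstands aqueous trifluoroacetic acid, so no acid-labile aryl sulfate monoester is ever exposed to acid.

Step 9
Reactants: 15 apigenin 7-(neopentyl sulfate)
Product: 16 sodium apigenin 7-sulfate
Conditions: NaN3 (2 equiv), DMF, 65 °C; C18 reverse-phase chromatography (H2O–MeOH) to remove all azide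
Reagents that add atoms: sodium azide, [Na+].[N-]=[N+]=[N-]
Why: SN2 dealkylation of a neopentyl sulfate diester, in which the small, weakly basic azide ion attacks the neopentyl CH2 in a warm dipolar aprotic solvent and releases the aryl sulfate monoanion as an excellent leaving group without disturbing the free phenols.

Step 10
Reactants: 16 sodium apigenin 7-sulfate
Product: 17 apigenin 7-sulfate (hydrogen sulfate form, target)
Conditions: strong-acid sulfonic resin (H+ form), H2O–MeOH, 0–5 °C; immediate freeze-drying, cold storage
Reagents that add atoms: none
Why: Cation exchange on a sulfonic acid resin replaces Na+ by H+ without any soluble acid, and cold elution with prompt lyophilisation limits the acid-catalysed solvolysis to which aryl hydrogen sulfates are prone.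

Compound list
1 | neopentyl alcohol | CC(C)(C)CO | starting material
2 | sulfuryl chloride | O=S(=O)(Cl)Cl | starting material
3 | neopentyl chlorosulfate | CC(C)(C)COS(=O)(=O)Cl | intermediate
4 | 3,5-bis(benzyloxy)phenol | Oc1cc(OCc2ccccc2)cc(OCc2ccccc2)c1 | starting material
5 | 3,5-bis(benzyloxy)phenyl neopentyl sulfate | CC(C)(C)COS(=O)(=O)Oc1cc(OCc2ccccc2)cc(OCc2ccccc2)c1 | intermediate
6 | 3,5-dihydroxyphenyl neopentyl sulfate | CC(C)(C)COS(=O)(=O)Oc1cc(O)cc(O)c1 | intermediate
7 | 3,5-dihydroxy-4-iodophenyl neopentyl sulfate | CC(C)(C)COS(=O)(=O)Oc1cc(O)c(I)c(O)c1 | intermediate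
8 | 4-hydroxybenzaldehyde | O=Cc1ccc(O)cc1 | starting material
9 | 4-(methoxymethoxy)benzaldehyde | O=Cc1ccc(OCOC)cc1 | intermediate
10 | 1-ethynyl-4-(methoxymethoxy)benzene | C#Cc1ccc(OCOC)cc1 | intermediate
11 | carbon monoxide | [C-]#[O+] | starting material
12 | 3,5-dihydroxy-4-{3-[4-(methoxymethoxy)phenyl]prop-2-ynoyl}phenyl neopentyl sulfate | COCOc1ccc(C#CC(=O)c2c(O)cc(OS(=O)(=O)OCC(C)(C)C)cc2O)cc1 | intermediate
13 | 4-{(E)-3-(diethylamino)-3-[4-(methoxymethoxy)phenyl]prop-2-enoyl}-3,5-dihydroxyphenyl neopentyl sulfate | CCN(CC)/C(c1ccc(OCOC)cc1)=C/C(=O)c1c(O)cc(OS(=O)(=O)OCC(C)(C)C)cc1O | intermediate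
14 | 5-hydroxy-2-[4-(methoxymethoxy)phenyl]-4-oxo-4H-chromen-7-yl neopentyl sulfate | COCOc1ccc(-c2cc(=O)c3c(O)cc(OS(=O)(=O)OCC(C)(C)C)cc3o2)cc1 | intermediate
15 | 5-hydroxy-2-(4-hydroxyphenyl)-4-oxo-4H-chromen-7-yl neopentyl sulfate | CC(C)(C)COS(=O)(=O)Oc1cc(O)c2c(=O)cc(-c3ccc(O)cc3)oc2c1 | intermediate
16 | sodium 5-hydroxy-2-(4-hydroxyphenyl)-4-oxo-4H-chromen-7-yl sulfate | [Na+].[O-]S(=O)(=O)Oc1cc(O)c2c(=O)cc(-c3ccc(O)cc3)oc2c1 | intermediate
17 | apigenin 7-sulfate, 5-hydroxy-2-(4-hydroxyphenyl)-4-oxo-4H-chromen-7-yl hydrogen sulfate | O=c1cc(-c2ccc(O)cc2)oc2cc(OS(=O)(=O)O)cc(O)c12 | target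

Total step count: 10
Longest linear sequence: 8 steps (1, 2, 3, 4, 7, 8, 9, 10)

Steps most likely to fail

Step 7. Several processes could compete with the annulation:
- direct alkynylation outrunning CO insertion, followed by 5-endo closure
- interception of the aroyl–palladium species by diethylamine
- 5-exo closure
- reductive loss of iodine from the electron-rich ring
- aminolysis at sulfur once the electron-poor chromone has formed

The fallback gives up ring construction and chooses the oxygen by acidity instead of symmetry. It sets out from chlorosulfate 3. Purchased apigenin F1 is treated with one equivalent of K2CO3 in DMF at 0 °C and then with one equivalent of 3. The most acidic and unchelated 7-OH should be sulfonylated ahead of the 4'-OH, and the hydrogen-bonded 5-OH should stay inert. The route is rejoined at 15.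

Step 4. The risks are poor site selectivity between the carbon flanked by two hydroxyls and the carbons next to the diester, over-iodination, and migration or loss of iodine on contact with acid. The fallback replaces electrophilic substitution by directed ortho-metalation and installs the sulfate afterwards. It sets out from 4.
- Silylation (TIPSCl, imidazole, DMF) gives [3,5-bis(benzyloxy)phenoxy]triisopropylsilane F2.
- Hydrogenolysis (H2, Pd/C) gives 5-(triisopropylsilyloxy)benzene-1,3-diol F3.
- MOMCl with iPr2NEt gives [3,5-bis(methoxymethoxy)phenoxy]triisopropylsilane F4.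
- n-BuLi in THF at 0 °C lithiates the carbon between the two cooperating MOM ethers, because the bulky, non-directing silyl ether shields its own neighbours. Quenching with I2 gives [4-iodo-3,5-bis(methoxymethoxy)phenoxy]triisopropylsilane F5.
- TBAF at 0 °C frees 4-iodo-3,5-bis(methoxymethoxy)phenol F6.
- NaH and then 3 give 4-iodo-3,5-bis(methoxymethoxy)phenyl neopentyl sulfate F7.
- Brief exposure to TFA–CH2Cl2–H2O at 0 °C removes both acetals.

The route is rejoined at 7.

Step 9. Azide may attack sulfur rather than the hindered CH2 and expel the well-stabilised chromone 7-oxide, so that the whole sulfate is lost. The SN2 reaction at a neopentyl carbon may also be slow. The fallback unmasks the sulfate before the aryl group becomes a good leaving group and carries it through the annulation as an amine-inert anion. It sets out from 7. NaN3 in DMF at 65 °C gives sodium 3,5-dihydroxy-4-iodophenyl sulfate F8, which is freed from azide by reverse-phase chromatography. F8 is then annulated with purchased 4-ethynylphenol F9 and CO 11 under the catalyst system of step 7, so no acid-labile B-ring protecting group is needed. Passage over a Na+-form resin rejoins the route at 16.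

Further compounds
F1 | step 7 | apigenin (purchased) | O=c1cc(-c2ccc(O)cc2)oc2cc(O)cc(O)c12
F2 | step 4 | [3,5-bis(benzyloxy)phenoxy]triisopropylsilane | CC(C)[Si](Oc1cc(OCc2ccccc2)cc(OCc2ccccc2)c1)(C(C)C)C(C)C
F3 | step 4 | 5-(triisopropylsilyloxy)benzene-1,3-diol | CC(C)[Si](Oc1cc(O)cc(O)c1)(C(C)C)C(C)C
F4 | step 4 | [3,5-bis(methoxymethoxy)phenoxy]triisopropylsilane | COCOc1cc(OCOC)cc(O[Si](C(C)C)(C(C)C)C(C)C)c1
F5 | step 4 | [4-iodo-3,5-bis(methoxymethoxy)phenoxy]triisopropylsilane | COCOc1cc(O[Si](C(C)C)(C(C)C)C(C)C)cc(OCOC)c1I
F6 | step 4 | 4-iodo-3,5-bis(methoxymethoxy)phenol | COCOc1cc(O)cc(OCOC)c1I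
F7 | step 4 | 4-iodo-3,5-bis(methoxymethoxy)phenyl neopentyl sulfate | COCOc1cc(OS(=O)(=O)OCC(C)(C)C)cc(OCOC)c1I
F8 | step 9 | sodium 3,5-dihydroxy-4-iodophenyl sulfate | [Na+].[O-]S(=O)(=O)Oc1cc(O)c(I)c(O)c1
F9 | step 9 | 4-ethynylphenol (purchased) | C#Cc1ccc(O)cc1
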